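The question is how much target the midnight flask holds at 5.7 min: it is charged like the noon run but has target in it from the start. The two exponents of the opening rate are asked as well.

| flask | starting material | coupling partner | target | time |
|---|---|---|---|---|
| noon | 1.00 M | 1.10 M |  |  |
| spring | 0.500 M | 0.600 M |  |  |
| winter | 1.00 M | 1.70 M |  |  |
| summer | 1.50 M | 1.10 M |  |  |
| midnight | 1.00 M | 1.10 M | 0.300 M | 5.7 min |

- noon run (time / min: [target] / M): 0.23: 0; 0.39: 0.002; 0.67: 0.012; 1.1: 0.052; 1.9: 0.142; 3.3: 0.315; 5.7: 0.405
- spring run (time / min: [target] / M): 0.23: 0; 0.39: 0; 0.67: 0; 1.1: 0.008; 1.9: 0.026; 3.3: 0.062; 5.7: 0.123
- winter run (time / min: [target] / M): 0.23: 0.003; 0.39: 0.010; 0.67: 0.028; 1.1: 0.095; 1.9: 0.282; 3.3: 0.445; 5.7: 0.428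
- summer run (time / min: [target] / M): 0.23: 0; 0.39: 0.012; 0.67: 0.036; 1.1: 0.095; 1.9: 0.308; 3.3: 0.555; 5.7: 0.651

(each reading ± 0.003 M)

- Overall: starting material + coupling partner -> target.
- Constant volume, constant temperature.
- An order is taken over about fifteen percent of the charge, up and down.
- A share of target counts the target that was charged too.

- how the opening rate goes with [coupling partner] round the charge of the noon run: the exponent of the rate at two percent of starting material gone to target
- how the opening rate goes with [starting material] round the charge of the noon run: the exponent of the rate at two percent of starting material gone to target (one fixed amount of target, the same in the runs compared)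
- target in the midnight run at 5.7 min, as a share of the starting material charged

The neighbour to read is the noon run, and what I carry from it is the kept share: target made by 5.7 min per starting material charged, 40.5%. Starting material is the limiting reagent there, at 1.00 M against 1.10 M of coupling partner. The noon run needs 3.3 min to reach 0.315 M of target, and then it slows: its last stretch climbs at 0.0375 M min⁻¹, less than the 0.124 M min⁻¹ of the stretch before. So in the noon run the rate falls while target climbs, and by 3.3 min at most 0.685 M of starting material remains. The midnight flask opens with about that target, 0.300 M, but with c(starting material) at 1.00 M, more than that remainder, and it has the whole 5.7 min ahead of it.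

I therefore freeze the kept share. In the winter run, with coupling partner raised to 1.70 M, the share at 5.7 min reads 42.8%. The spring run, at 24.6%, lies below the noon share and is still climbing, so I hold the rule near the noon charge. My reckoning is the charged target plus the noon gain, which comes to 70.5% of the starting material charged. The forecast gives 52%, with exponents 0.8 in coupling partner and 1 in starting material, and it says the midnight flask “gains less than noon did”. There my reckoning and the forecast differ.

The midnight flask gives 72.6%, and the exponents are 0.69 in coupling partner and 0.81 in starting material. Behind the readings stands this scheme:

    starting material → intermediate (0.2016 min⁻¹)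
    intermediate + coupling partner → target (0.3120 M⁻¹ min⁻¹)
    intermediate → side product (0.1038 min⁻¹)
    target + coupling partner → side product (0.2346 M⁻¹ min⁻¹)
    starting material + coupling partner + target → 2 target (1.404 M⁻² min⁻¹)

A power law fitted to the runs leaves a root mean square residual of 17 in units of the scatter. The net gain of target over the charge in the midnight flask is 42.6% of its starting material, more than the noon share of 40.5%. On the summer run, the share predicts 0.608 M from 1.50 M of starting material, less than the 0.651 M read at 5.7 min.

Readings and results were generated by integration for substances that don't exist; noise was put on by code.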